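**Plan**

- Retrosynthesis: the benzyl ethers and a C8 bromine blocking group on the lower unit come off last. The upper 3-OH/4-H pair is taken back to the C3=C4 alkene of a 4-aryl-flav-3-ene. Ring C of the upper unit is then cut at both O1–C8a and C4–C4a, releasing ring A as an aryne and leaving an aldol. The aldol is cut at C2–C3 and at the C6–acyl bond of the lower unit.
- Forward: protected, C8-brominated gallocatechin is acetylated at C6, condensed to a chalcone and β-hydroxylated to an aldol. Ring A of the upper unit is then annulated onto this aldol, which closes ring C, and hydroboration and hydrogenolysis finish the route.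
- Enabling feature: in ring A of the upper unit the adjacent carbons C8a and C4a carry O1 and C4, and the C5 oxygen is ortho to C4a. This is the polarity pattern of a 3-alkoxybenzyne (nucleophile enters meta to the alkoxy group, carbanion forms ortho to it). O1 and C4 are 1,3-related through C2–C3 of ring C, i.e. an aldol whose ketone carbon already carries C6 of the lower unit, so the 4→6 link is fixed by construction.
- Stereochemistry: the lower unit (2R,3S) comes from (+)-gallocatechin. Upper C2 comes from ligand-controlled conjugate borylation. Upper C3 and C4 come from syn hydroboration anti to the C2 aryl, giving 2,3-trans-3,4-trans (4α).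

Key step: step 8

Remark on the chemistry: compounds 1, 5 and 9 are taken as purchasable. Abbreviations used in names: TBP = 3,4,5-tris(benzyloxy)phenyl; LU = (2R,3S)-3,5,7-tris(benzyloxy)-8-bromo-2-TBP-chroman-6-yl (the protected lower unit, attached through C6).

**Route**

Step 1
Reactants: 1 (+)-gallocatechin
Product: 2 hexa-O-benzyl-(+)-gallocatechin, (2R,3S)-3,5,7-tris(benzyloxy)-2-TBP-chromane
Conditions: BnBr (8 equiv), NaH (7.5 equiv), DMF, −20 °C to rt, argon
Reagents that add atoms: benzyl bromide, BrCc1ccccc1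
Why: Williamson etherification of the five phenols and the secondary 3-hydroxyl with excess base and benzyl bromide should give the fully protected flavan without touching C2 or C3.

Step 2
Reactants: 2 hexa-O-benzyl-(+)-gallocatechin
Product: 3 8-bromo-hexa-O-benzyl-(+)-gallocatechin
Conditions: NBS (1.0 equiv), CH2Cl2, −78 °C to 0 °C
Reagents that add atoms: N-bromosuccinimide, O=C1CCC(=O)N1Br
Why: Electrophilic aromatic bromination of O-benzylated flavan-3-ols is known to occur at C8 of the phloroglucinol-type ring A, which leaves C6 as the only nucleophilic position of that ring and installs a blocking group that hydrogenolysis removes at the end.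

Step 3
Reactants: 3 8-bromo-hexa-O-benzyl-(+)-gallocatechin
Product: 4 6-acetyl-8-bromo-hexa-O-benzyl-(+)-gallocatechin (LU–C(=O)CH3)
Conditions: AcOH, (CF3CO)2O, H3PO4 (85%, cat.), CH2Cl2, 0 °C to rt
Reagents that add atoms: acetic acid, CC(=O)O
Why: Friedel–Crafts acylation by the mixed anhydride acetyl trifluoroacetate should take place at C6, the only free position of the triply oxygen-activated ring A, and the absence of a metal Lewis acid avoids chelation-driven loss of the benzyl ethers ortho to the new ketone.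

Step 4
Reactants: 4 6-acetyl-8-bromo-hexa-O-benzyl-(+)-gallocatechin; 5 3,4,5-tris(benzyloxy)benzaldehyde
Product: 6 (E)-1-LU-3-TBP-prop-2-en-1-one (chalcone)
Conditions: KOH (aq.), EtOH/THF, rt
Reagents that add atoms: none
Why: Claisen–Schmidt condensation of the methyl ketone enolate with the non-enolisable aldehyde followed by E1cB loss of water should give the (E)-enone.

Step 5
Reactants: 6 chalcone
Product: 8 (3S)-3-hydroxy-1-LU-3-TBP-propan-1-one (aldol), via pinacol boronate 7 (not isolated)
Conditions: B2pin2, CuCl (cat.), NaOtBu (cat.), Josiphos-type ferrocenyl bisphosphine (cat., enantiomer chosen to give the (S)-boronate), MeOH (2 equiv), THF, rt; then NaBO3·4H2O, THF/H2O, 0 °C to rt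
Reagents that add atoms: sodium perborate, [Na+].[Na+].O[B-]1(O)OO[B-](O)(O)OO1 (hydroxyl oxygen of 8); bis(pinacolato)diboron, CC1(C)OB(OC1(C)C)B1OC(C)(C)C(C)(C)O1 (boron of 7 only)
Why: Copper-catalysed enantioselective conjugate borylation of the enone, in which the ligand directs the copper boryl to one face of the β-carbon and so sets the future C2 of the upper unit, followed by stereoretentive oxidation of the C–B bond, should give the (S)-aldol.

Step 6
Reactants: 9 3,5-bis(benzyloxy)phenol
Product: 10 2-bromo-3,5-bis(benzyloxy)phenol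
Conditions: NBS (1.0 equiv), CH2Cl2, −78 °C
Reagents that add atoms: N-bromosuccinimide, O=C1CCC(=O)N1Br
Why: Electrophilic bromination should occur ortho to the free hydroxyl (positions 2 and 6 are equivalent), in preference to the more hindered position between the two benzyloxy groups.

Step 7
Reactants: 10 2-bromo-3,5-bis(benzyloxy)phenol
Product: 13 3,5-bis(benzyloxy)-2-(trimethylsilyl)phenyl trifluoromethanesulfonate, via aryl trimethylsilyl ether 11 (not isolated), via lithium 2-silylphenoxide 12 (not isolated)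
Conditions: (Me3Si)2NH, THF, 65 °C, then evaporation; n-BuLi, THF, −78 °C; Tf2O, −78 °C to rt
Reagents that add atoms: hexamethyldisilazane, C[Si](C)(C)N[Si](C)(C)C; trifluoromethanesulfonic anhydride, O=S(=O)(OS(=O)(=O)C(F)(F)F)C(F)(F)F
Why: O-silylation, bromine–lithium exchange and retro-Brook O-to-C silyl migration should give the ortho-silyl phenoxide, which is triflated to the usual fluoride-triggered aryne precursor.

Step 8
Reactants: 8 (S)-aldol; 13 ortho-silylaryl triflate
Product: 17 (2S)-5,7-bis(benzyloxy)-2-TBP-4-LU-2H-chromene (4-aryl-flav-3-ene), via 3,5-bis(benzyloxy)benzyne 14 (not isolated), via aryl anion 15 (not isolated), via C4 carbinol 16 (not isolated)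
Conditions: CsF (3 equiv), 18-crown-6 (cat.), THF, rt, slow addition of 13 (1.3 equiv); then CF3CO2H, 0 °C; Et3N quench
Reagents that add atoms: none
Why: Proposed new method: fluoride-induced 1,2-elimination of 13 releases benzyne 14, the fluoride-activated C2 hydroxyl of 8 adds to the aryne carbon meta to the 3-benzyloxy group (O1–C8a), the resulting carbanion of 15 sits ortho to that benzyloxy group at the future C4a and adds to the neighbouring ketone carbon (C4–C4a) to give carbinol 16, and trifluoroacetic acid dehydrates 16 through the doubly benzylic C4 cation to flav-3-ene 17. The closest known reaction type is the aryne annulation of ortho-hydroxyaryl and ortho-aminoaryl ketones or esters (heteroatom arylation, then intramolecular addition of the aryl anion to the carbonyl, giving xanthenols, xanthones and acridines); what is new is an aliphatic aldol hydroxyl as the nucleophile. Ring C closes by 6-exo-trig attack of the C4a carbanion on the C4 carbonyl. The only new stereocentre, the C4 carbinol of 16, needs no control because dehydration erases it, and C2 keeps the configuration of 8 because its C–O bond is never broken. The step needs regioselective addition to the aryne, which the inductive effect and ring distortion of the 3-alkoxy group should secure, and it needs carbonyl capture to outrun protonation of 15 and retro-aldol cleavage of 8, for which the aprotic solvent, the six-membered transition state and the slow release of the aryne are relied on.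

Step 9
Reactants: 17 4-aryl-flav-3-ene
Product: 19 (2R,3S)-5,7-bis(benzyloxy)-2-TBP-4α-LU-chroman-3-ol (2,3-trans-3,4-trans), via C3 alkylborane 18 (not isolated)
Conditions: BH3·THF, THF, 0 °C to rt; then NaOH (aq.), H2O2 (30%), 0 °C to rt
Reagents that add atoms: hydrogen peroxide, OO (hydroxyl oxygen of 19); borane–tetrahydrofuran, [BH3-][O+]1CCCC1 (boron of 18 only)
Why: Hydroboration–oxidation of a flav-3-ene should add boron to the less substituted C3 and hydrogen to C4 in a syn fashion from the face anti to the C2 aryl, and oxidation with retention then gives the 3-hydroxyl trans to the C2 aryl and the C4 aryl trans to the 3-hydroxyl.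

Step 10
Reactants: 19 undeca-O-benzyl bromo dimer
Product: 20 target
Conditions: H2 (1 atm), Pd(OH)2 on carbon, Et3N (2 equiv), THF/MeOH/H2O, rt; filtration under argon, Sephadex LH-20, lyophilisation
Reagents that add atoms: none
Why: Palladium-catalysed hydrogenolysis should cleave all eleven benzyl ethers and, with the amine as acid scavenger, the aryl C–Br bond, without affecting the five stereocentres.

**Compound list**

1 | (+)-gallocatechin, (2R,3S) | Oc1cc(O)c2c(c1)O[C@H](c1cc(O)c(O)c(O)c1)[C@@H](O)C2 | starting material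
2 | hexa-O-benzyl-(+)-gallocatechin | O(Cc1ccccc1)c1cc(OCc2ccccc2)c2c(c1)O[C@H](c1cc(OCc3ccccc3)c(OCc3ccccc3)c(OCc3ccccc3)c1)[C@@H](OCc1ccccc1)C2 | intermediate
3 | 8-bromo-hexa-O-benzyl-(+)-gallocatechin | O(Cc1ccccc1)c1cc(OCc2ccccc2)c2c(c1Br)O[C@H](c1cc(OCc3ccccc3)c(OCc3ccccc3)c(OCc3ccccc3)c1)[C@@H](OCc1ccccc1)C2 | intermediate
4 | 6-acetyl-8-bromo-hexa-O-benzyl-(+)-gallocatechin | O(Cc1ccccc1)c1c(C(C)=O)c(OCc2ccccc2)c2c(c1Br)O[C@H](c1cc(OCc3ccccc3)c(OCc3ccccc3)c(OCc3ccccc3)c1)[C@@H](OCc1ccccc1)C2 | intermediate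
5 | 3,4,5-tris(benzyloxy)benzaldehyde | O=Cc1cc(OCc2ccccc2)c(OCc2ccccc2)c(OCc2ccccc2)c1 | starting material
6 | (E)-1-LU-3-TBP-prop-2-en-1-one (chalcone) | O(Cc1ccccc1)c1c(C(=O)/C=C/c2cc(OCc3ccccc3)c(OCc3ccccc3)c(OCc3ccccc3)c2)c(OCc2ccccc2)c2c(c1Br)O[C@H](c1cc(OCc3ccccc3)c(OCc3ccccc3)c(OCc3ccccc3)c1)[C@@H](OCc1ccccc1)C2 | intermediate
7 | (3S)-3-(pinacolboryl)-1-LU-3-TBP-propan-1-one | O(Cc1ccccc1)c1c(C(=O)C[C@H](B2OC(C)(C)C(C)(C)O2)c2cc(OCc3ccccc3)c(OCc3ccccc3)c(OCc3ccccc3)c2)c(OCc2ccccc2)c2c(c1Br)O[C@H](c1cc(OCc3ccccc3)c(OCc3ccccc3)c(OCc3ccccc3)c1)[C@@H](OCc1ccccc1)C2 | intermediate (not isolated)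
8 | (3S)-3-hydroxy-1-LU-3-TBP-propan-1-one (aldol) | O(Cc1ccccc1)c1c(C(=O)C[C@H](O)c2cc(OCc3ccccc3)c(OCc3ccccc3)c(OCc3ccccc3)c2)c(OCc2ccccc2)c2c(c1Br)O[C@H](c1cc(OCc3ccccc3)c(OCc3ccccc3)c(OCc3ccccc3)c1)[C@@H](OCc1ccccc1)C2 | intermediate
9 | 3,5-bis(benzyloxy)phenol | Oc1cc(OCc2ccccc2)cc(OCc2ccccc2)c1 | starting material
10 | 2-bromo-3,5-bis(benzyloxy)phenol | Oc1cc(OCc2ccccc2)cc(OCc2ccccc2)c1Br | intermediate
11 | [2-bromo-3,5-bis(benzyloxy)phenoxy]trimethylsilane | C[Si](C)(C)Oc1cc(OCc2ccccc2)cc(OCc2ccccc2)c1Br | intermediate (not isolated)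
12 | lithium 3,5-bis(benzyloxy)-2-(trimethylsilyl)phenoxide | [Li+].[O-]c1cc(OCc2ccccc2)cc(OCc2ccccc2)c1[Si](C)(C)C | intermediate (not isolated)
13 | 3,5-bis(benzyloxy)-2-(trimethylsilyl)phenyl trifluoromethanesulfonate | FC(F)(F)S(=O)(=O)Oc1cc(OCc2ccccc2)cc(OCc2ccccc2)c1[Si](C)(C)C | intermediate
14 | 3,5-bis(benzyloxy)benzyne | C1#CC(OCc2ccccc2)=CC(OCc2ccccc2)=C1 | intermediate (not isolated)
15 | cesium salt of the O-arylated aldol carbanion (anion at the ring carbon between the ether oxygen and the 3-benzyloxy group; carbinol carbon S) | [Cs+].O(Cc1ccccc1)c1c(C(=O)C[C@H](Oc2cc(OCc3ccccc3)cc(OCc3ccccc3)[c-]2)c2cc(OCc3ccccc3)c(OCc3ccccc3)c(OCc3ccccc3)c2)c(OCc2ccccc2)c2c(c1Br)O[C@H](c1cc(OCc3ccccc3)c(OCc3ccccc3)c(OCc3ccccc3)c1)[C@@H](OCc1ccccc1)C2 | intermediate (not isolated)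
16 | (2S)-5,7-bis(benzyloxy)-2-TBP-4-LU-chroman-4-ol (C4 epimers, configuration immaterial) | O(Cc1ccccc1)c1cc(OCc2ccccc2)c2c(c1)O[C@H](c1cc(OCc3ccccc3)c(OCc3ccccc3)c(OCc3ccccc3)c1)CC2(O)c1c(OCc2ccccc2)c(Br)c2c(c1OCc1ccccc1)C[C@H](OCc1ccccc1)[C@@H](c1cc(OCc3ccccc3)c(OCc3ccccc3)c(OCc3ccccc3)c1)O2 | intermediate (not isolated)
17 | (2S)-5,7-bis(benzyloxy)-2-TBP-4-LU-2H-chromene | O(Cc1ccccc1)c1cc(OCc2ccccc2)c2c(c1)O[C@H](c1cc(OCc3ccccc3)c(OCc3ccccc3)c(OCc3ccccc3)c1)C=C2c1c(OCc2ccccc2)c(Br)c2c(c1OCc1ccccc1)C[C@H](OCc1ccccc1)[C@@H](c1cc(OCc3ccccc3)c(OCc3ccccc3)c(OCc3ccccc3)c1)O2 | intermediate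
18 | 3-boryl (BH2) adduct of 17, boron trans to the C2 aryl, C4 hydrogen cis to boron | O(Cc1ccccc1)c1cc(OCc2ccccc2)c2c(c1)O[C@H](c1cc(OCc3ccccc3)c(OCc3ccccc3)c(OCc3ccccc3)c1)[C@@H](B)[C@@H]2c1c(OCc2ccccc2)c(Br)c2c(c1OCc1ccccc1)C[C@H](OCc1ccccc1)[C@@H](c1cc(OCc3ccccc3)c(OCc3ccccc3)c(OCc3ccccc3)c1)O2 | intermediate (not isolated)
19 | (2R,3S)-5,7-bis(benzyloxy)-2-TBP-4α-LU-chroman-3-ol (2,3-trans-3,4-trans) | O(Cc1ccccc1)c1cc(OCc2ccccc2)c2c(c1)O[C@H](c1cc(OCc3ccccc3)c(OCc3ccccc3)c(OCc3ccccc3)c1)[C@@H](O)[C@@H]2c1c(OCc2ccccc2)c(Br)c2c(c1OCc1ccccc1)C[C@H](OCc1ccccc1)[C@@H](c1cc(OCc3ccccc3)c(OCc3ccccc3)c(OCc3ccccc3)c1)O2 | intermediate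
20 | target | Oc1cc(O)c2c(c1)O[C@H](c1cc(O)c(O)c(O)c1)[C@@H](O)[C@@H]2c1c(O)cc2c(c1O)C[C@H](O)[C@@H](c1cc(O)c(O)c(O)c1)O2 | target

**Summary**

Total step count: 10. Longest linear sequence: 8 steps (steps 1, 2, 3, 4, 5, 8, 9, 10); steps 6 and 7 make the aryne precursor on a side branch.

Steps most likely to fail:

1. Step 8 (proposed new method). The aryl anion may be protonated before it reaches the hindered di-ortho-alkoxyaryl ketone, giving only O-arylation, or the aldol may undergo retro-aldol cleavage or elimination under fluoride. The fallback is the known Lewis-acid interflavan coupling; it sets out from compound 3 (with fresh 1) and comes back to the route at compound 19. (+)-Gallocatechin 1 is benzylated on its five phenols only (BnBr, K2CO3, DMF) to give 5,7,3',4',5'-penta-O-benzylgallocatechin F1. Oxidation at C4 with DDQ in the presence of 2-ethoxyethanol (CH2Cl2, rt) gives the 4-(2-ethoxyethoxy) ether F2. TMSOTf (CH2Cl2, −78 °C) ionises F2, and the C4 cation should be captured by C6 of the C8-blocked nucleophile 3 (used in excess), entering trans to the 3-hydroxyl, to give 19 directly.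

2. Step 3. Acylation may be sluggish at the hindered C6, may compete on ring B of the lower unit, or the acid may cause loss or migration of benzyl groups. The fallback sets out from compound 3 and comes back at compound 4. Vilsmeier–Haack formylation (POCl3, DMF, 0 °C to 60 °C) should give the 6-carbaldehyde F3. Addition of MeMgBr (THF, −78 °C) gives the 1-hydroxyethyl compound F4, and Dess–Martin periodinane (CH2Cl2, rt) oxidises it to ketone 4.

3. Step 9. Hydroboration of the crowded C3=C4 bond, flanked by two di-ortho-substituted aryl groups, may be slow, and facial selectivity may be incomplete. The fallback sets out from compound 17 and comes back at compound 19. Epoxidation with dimethyldioxirane (acetone/CH2Cl2, −40 °C) anti to the C2 aryl gives the 3,4-epoxide F5. Reductive opening with BH3·THF (THF, 0 °C) then ionises the benzylic C4–O bond and delivers hydride from the oxygen-bound borane to the same face, which should give 19 with the same relative configuration.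

**Further compounds**

F1 | step 8 | 5,7,3',4',5'-penta-O-benzyl-(+)-gallocatechin (3-OH free) | O(Cc1ccccc1)c1cc(OCc2ccccc2)c2c(c1)O[C@H](c1cc(OCc3ccccc3)c(OCc3ccccc3)c(OCc3ccccc3)c1)[C@@H](O)C2
F2 | step 8 | 4-(2-ethoxyethoxy) ether of F1 (either C4 epimer or the mixture, since C4 is ionised on coupling) | O(Cc1ccccc1)c1cc(OCc2ccccc2)c2c(c1)O[C@H](c1cc(OCc3ccccc3)c(OCc3ccccc3)c(OCc3ccccc3)c1)[C@@H](O)C2OCCOCC
F3 | step 3 | 6-formyl-8-bromo-hexa-O-benzyl-(+)-gallocatechin | O(Cc1ccccc1)c1c(C=O)c(OCc2ccccc2)c2c(c1Br)O[C@H](c1cc(OCc3ccccc3)c(OCc3ccccc3)c(OCc3ccccc3)c1)[C@@H](OCc1ccccc1)C2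
F4 | step 3 | 6-(1-hydroxyethyl)-8-bromo-hexa-O-benzyl-(+)-gallocatechin (carbinol epimers) | O(Cc1ccccc1)c1c(C(C)O)c(OCc2ccccc2)c2c(c1Br)O[C@H](c1cc(OCc3ccccc3)c(OCc3ccccc3)c(OCc3ccccc3)c1)[C@@H](OCc1ccccc1)C2
F5 | step 9 | 3,4-epoxide of 17, oxygen on the face anti to the C2 aryl | O(Cc1ccccc1)c1cc(OCc2ccccc2)c2c(c1)O[C@H](c1cc(OCc3ccccc3)c(OCc3ccccc3)c(OCc3ccccc3)c1)[C@H]4O[C@]42c1c(OCc2ccccc2)c(Br)c2c(c1OCc1ccccc1)C[C@H](OCc1ccccc1)[C@@H](c1cc(OCc3ccccc3)c(OCc3ccccc3)c(OCc3ccccc3)c1)O2
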